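The numbers of this flask were chosen freely, and the outcome is calculated.

In a one-step world the yield is the fraction of the substrate charge converted, but this flask has a reversible step behind the first, so conversion is not yet the answer.

substrate 0.0020 M; reagent 3.00 mM; time 4.0 min

    substrate + reagent → intermediate (k1 = 172 L mol⁻¹ s⁻¹)
    intermediate ⇌ target (K2 = 0.720, k2 = 0.0664 s⁻¹)
    reagent → decomposition product (k3 = 1.53 × 10⁻⁴ s⁻¹)

1. target at 4.0 min, in percent of the substrate charged
2. intermediate at 4.0 min, in percent of the substrate charged

First I ask whether the reagent reaches the substrate or decomposes. Per unit of reagent, at the charge, dividing the rate of step 1 by that of step 3 cancels the reagent and gives 2250, so at the start it goes to the substrate far faster than it decomposes, and with 1.50 equivalents charged I take the conversion as 1.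

Next I ask whether the pair of intermediate and target comes to balance in the time given. Its relaxation half-life of 0.0728 min is shorter than the 4.0 min, so I may set the forward and backward rates of step 2 equal. Time then drops out, and the fraction of the pair standing as target, which I call the balance share, is 0.419; this is thermodynamic control. My reckoning is 41.9% target and 58.1% intermediate.

The forecast gives 41.9% and 58.1%, holding that “essentially all of it has passed into the intermediate/target pair”. The simulation gives 41.9% target and 58.1% intermediate.

The remaining 0.581 of the pair stays as intermediate because target runs back: with that backward run struck out, intermediate at the asked time falls from 58.1% to 0%.

The neighbour flask with 0.0018 M of reagent has 0.900 equiv, so I take that fraction of the substrate charge as the pair, and the balance share gives 37.7% target. The simulation of that neighbour flask gives 37.6% target, with reagent, the limiting reagent, at 0% of its charge and substrate at 10% of its charge.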